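## Structural features

The target is a flavonol. Ring A is a benzo ring with a 6,7-catechol, fused to the 4-pyranone ring C (O1, C2, C3, C4, C4a, C8a). Ring B, a 4'-hydroxy-3'-prenyloxyphenyl group, is joined to C2 by one aryl–carbon bond. The molecule is flat and has no stereocenter; the saturated intermediates carry two adjacent stereocenters, C2 and C3, and both disappear when ring C reaches the enol–ketone level. The fragile groups are the aryl prenyl ether, the catechol and the C3 enol. The prenyl ether is an allylic ether that ionizes under protic or Lewis acid and under zerovalent palladium, and its trisubstituted alkene is attacked by peracids, dioxiranes and hydrogenation catalysts; the catechol and enol are air-sensitive as anions. The real difficulty is twofold: only one of the five peripheral oxygens, O3', is alkylated, and C3 must be oxygenated without an electrophilic oxidant meeting the prenyl alkene. It follows that the phenol protecting groups should leave without acid, so silyl ethers cleaved by fluoride are used instead of acetals. The key step exploits three facts: C2 is benzylic and para to O4', C3 carries oxygen, and C4 is a carbonyl carbon bound to C4a. C2 and C3 are therefore the two carbons of a ring B glycidic ester whose ester carbon is C4, and once the ring A phenol has opened the epoxide at C2 only the C4–C4a bond is missing. C4a is ortho to O1 and para to O7, a site that a bromine atom marks without ambiguity; this mapping and the 3',4' pattern of ring B were checked atom by atom against the target and need no correction.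

## Logic of the disconnections

19 from 18: the three aryl O–Si bonds are cut last. Fluoride is the one deprotecting agent that leaves the allylic ether, the enol and the catechol alone. The gain is that every sensitive hydroxyl stays masked to the end. The demand is a buffered fluoride source, so that no phenoxide stands in air.

18 from 16 through 17: no skeletal bond is cut; the oxidation level at C3 is lowered. A saturated ring C with a C3 hydroxyl can be built from sp3 pieces, and its oxidation to 17 is followed by enolization to 18. The gain is that the C3 oxygen needs no late introduction and that C2 and C3 need no stereocontrol. The demand is an oxidant for a secondary alcohol that ignores a trisubstituted alkene and aryl silyl ethers.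

16 from 15: the O3–Si bond is cut. O3 must be masked in the organolithium step and free for the oxidation. The demand is cleavage of one alkyl silyl ether beside three aryl silyl ethers, which calls for weak acid and not fluoride.

15 from 12 through 13 and 14: the C4–C4a bond is cut. It is the only ring C bond joining a carbon that can be an ester carbon to a carbon that can be an aryl anion placed by a halogen. The gain is that ring C opens to the acyclic ether ester 12, made of a ring B three-carbon unit and a ring A phenol. The demand is that halogen–lithium exchange outruns both addition to the ester and removal of the C3 proton, and that acylation stops at the ketone.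

12 from 11: the O3–Si bond is cut; the forward step only masks the one acidic proton of 11.

11 from 6 and 10: the O1–C2 ether bond is cut. C2 is benzylic and para to O4', which makes it the electrophilic carbon of an epoxide, and the epoxide oxygen becomes O3 at no cost. The gain is two fragments of similar size. The demand is regioselective opening at the benzylic carbon by a weakly nucleophilic phenol, without acid strong enough to harm silyl or prenyl ethers.

6 from 4 and 5: the C2–C3 bond and the C2–O bond of the oxirane are cut (flavonoid numbering). This reduces the three-carbon unit to an aldehyde and a two-carbon ester with a leaving group. The demand is a base that does not attack the aryl silyl ether.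

4 from 3, and 3 from 1 and 2: the O4'–Si bond and then the O3'–prenyl bond are cut. Placing the prenyl group on the simplest diphenol at the outset settles the one-in-five differentiation. The demand is monoalkylation at O3 and not at the more acidic O4.

10 from 9, 9 from 7 through 8, and 7 from 1: the C–Br bond, the aryl C–O bond (traced back to an aryl–CHO bond) and two O–Si bonds are cut. Both aromatic rings then come from 1. The demand is bromination at the one ring position that is ortho to the free hydroxyl and para to the oxygen that becomes O7.

## Other disconnections considered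

Alternative 1: The cut removes C3 with its oxygen as a one-carbon ylide and opens ring C at C3–C4 and C2–C3.
- Forward key step: the O-aroyl salicyloyl chloride A2, which already holds ring B as an ester, would meet two equivalents of the alkoxymethylidene phosphorane A3. One equivalent is acylated at carbon and the second removes the proton. On heating, the acyl ylide would olefinate the neighbouring aryl ester carbonyl and give the 3-alkoxyflavone A1.
- In favour: ring C appears directly at the flavone oxidation level with O3 in place, no stereocenter is formed, and no oxidation follows the ring closure. On redox economy and on length after the ring closure (two deprotections against three steps) this plan is better than the chosen one. Ring B enters as a benzoic acid, which is as accessible as aldehyde 4.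
- Against: A2 is an acid chloride carrying three acetals and an allylic ether, so it must be made under strictly neutral conditions. The ring A partner is a 2-hydroxy-4,5-dioxygenated benzoic acid, which is further from 1 than phenol 10. The ester olefination needs heat, and excess A3 can attack the aroyl ester between molecules. The acetals of A1 still require protic acid beside the prenyl ether.
- Comparison: the mechanisms of the two plans are comparably well founded. The chosen plan is milder (−100 °C against heating) and draws both rings from one cheap aldehyde. The alternative gives a cleaner endgame but a longer and more delicate way to its precursor.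

Alternative 2: The cut removes C4 as carbon monoxide A7 and separates ring A, as the iodophenol A5, from ring B, as the terminal alkyne A6.
- Forward key step: with PdCl2(dppf) in diethylamine, zerovalent palladium would insert into the C–I bond, take up A7 and couple with A6 to an alkynyl ketone. The phenol oxygen would then add in the 6-endo sense to give flavone A4.
- In favour: three bonds and ring C form in one operation from two fragments of similar size. On convergence and bond economy this plan is clearly better than the chosen one. A5 would come from phenol 9 by iodination as easily as 10 comes by bromination.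
- Against: A4 has no oxygen at C3. Adding it later needs either C3 metalation, borylation and oxidation, or a dioxirane, and the dioxirane would epoxidize the prenyl alkene. Zerovalent palladium with a secondary amine is the combination that ionizes allylic aryl ethers, so the prenyl ether is at risk in the key step itself. Closure in the 5-exo sense to an aurone and coupling without carbonylation would compete. A6 costs a one-carbon homologation of the aldehyde.
- Comparison: the alternative wins on the ring-forming step taken alone. The chosen plan wins on what the structure needs, because the epoxide supplies O3 and no palladium or oxidant meets the prenyl group.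

Alternative 3: The cut is C3–C4, made in the reductive pinacol sense.
- Forward key step: SmI2 would reduce the two formyl groups of dialdehyde A9 and join the ring A aldehyde carbon to the alpha-aryloxy aldehyde carbon. This closes ring C as the flavan-3,4-diol A8, which a double oxidation and enolization would take to the flavonol.
- In favour: the conditions are neutral and cold, and neither acetals nor the prenyl ether react with SmI2. O3 is carried in from the start and the stereocenters are later erased; on both points this plan equals the chosen one. Six-membered pinacol closures are dependable.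
- Against: the C3 aldehyde of A9 has an aryloxy group on its alpha carbon, and ketyl intermediates expel such alpha leaving groups in competition with C–C coupling. The alpha C–H of A9 is benzylic, next to oxygen and next to a formyl group, so A9 would enolize and eliminate easily. Two alcohol oxidations are then needed in place of one, and a 1,2-diol can cleave under oxidation. Making A9 needs an ortho-formyl phenol and a partial ester reduction.
- Comparison: it is equal to the chosen plan on the origin of O3 and on stereochemical indifference, and weaker on mechanistic safety and step count.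

Key step: step 9

Remark on the chemistry: the three phenolic oxygens of the cyclization substrate are carried as silyl ethers (two TBS on ring A, one TIPS on ring B) and not as acetals, because acetal cleavage needs protic acid that an aryl prenyl ether cannot be trusted to survive, while fluoride leaves it untouched; the carbon skeleton, the bromide, the methyl ester, the C3 triethylsilyl ether and the C4–C4a bond formation are unchanged.

Abbreviations: TBS = tert-butyldimethylsilyl; TIPS = triisopropylsilyl; TES = triethylsilyl; prenyl = 3-methylbut-2-en-1-yl.

## Route

Step 1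
Reactants: 1 3,4-dihydroxybenzaldehyde; 2 prenyl bromide (1-bromo-3-methylbut-2-ene)
Product: 3 4-hydroxy-3-(prenyloxy)benzaldehyde
Conditions: NaH (2.1 equiv), DMSO, 20 °C; then 2 (1.0 equiv), 20 °C; dilute aq. HCl, 0 °C
Reagents that add atoms: none
Why: Williamson ether synthesis on the dianion of 1; the 4-phenoxide is delocalized into the para formyl group, so the 3-phenoxide is the more nucleophilic oxygen and takes the single equivalent of allylic bromide; no stereocenter is formed.

Step 2
Reactants: 3 4-hydroxy-3-(prenyloxy)benzaldehyde
Product: 4 3-(prenyloxy)-4-(triisopropylsilyloxy)benzaldehyde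
Conditions: TIPSCl, imidazole, DMF, 20 °C
Reagents that add atoms: chlorotriisopropylsilane (TIPSCl), CC(C)[Si](Cl)(C(C)C)C(C)C
Why: Standard silylation of a phenol with a silyl chloride and imidazole; the bulky TIPS ether is chosen because it should resist the amide base of step 3 and still leave with fluoride in step 12.

Step 3
Reactants: 4 3-(prenyloxy)-4-(triisopropylsilyloxy)benzaldehyde; 5 methyl chloroacetate
Product: 6 methyl 3-[3-(prenyloxy)-4-(triisopropylsilyloxy)phenyl]oxirane-2-carboxylate (racemic; trans isomer expected to predominate, any cis isomer carried along)
Conditions: NaN(SiMe3)2, THF, −78 → 0 °C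
Reagents that add atoms: none
Why: Darzens glycidic ester condensation: the sodium enolate of 5 adds to the aldehyde and the chlorohydrin alkoxide closes the epoxide by internal SN2 on warming; a hindered amide base in THF replaces the usual alkoxide in alcohol so that the aryl silyl ether is not cleaved; the two new stereocenters are set without control, which is harmless because step 11 erases both.

Step 4
Reactants: 1 3,4-dihydroxybenzaldehyde
Product: 7 3,4-bis(tert-butyldimethylsilyloxy)benzaldehyde
Conditions: TBSCl (2.3 equiv), imidazole, DMF, 20 °C
Reagents that add atoms: tert-butylchlorodimethylsilane (TBSCl), CC(C)(C)[Si](C)(C)Cl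
Why: Double silylation of a catechol with TBSCl and imidazole in DMF, a routine protection; the aldehyde is untouched.

Step 5
Reactants: 7 3,4-bis(tert-butyldimethylsilyloxy)benzaldehyde
Product: 9 3,4-bis(tert-butyldimethylsilyloxy)phenol, via aryl formate 8 (not isolated)
Conditions: mCPBA, CH2Cl2, 0 → 20 °C; then Et3N, MeOH, 0 °C
Reagents that add atoms: 3-chloroperoxybenzoic acid (mCPBA), O=C(OO)c1cccc(Cl)c1
Why: Baeyer–Villiger oxidation of an electron-rich benzaldehyde (aryl migration) gives formate 8, and amine-promoted methanolysis of this very labile ester frees the phenol under conditions that aryl TBS ethers should survive; the peracid meets only the ring A fragment, which has no alkene.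

Step 6
Reactants: 9 3,4-bis(tert-butyldimethylsilyloxy)phenol
Product: 10 2-bromo-4,5-bis(tert-butyldimethylsilyloxy)phenol
Conditions: NBS (1.0 equiv), CH2Cl2, −78 → 0 °C
Reagents that add atoms: N-bromosuccinimide (NBS), O=C1CCC(=O)N1Br
Why: Electrophilic bromination of a phenol with NBS; of the two positions ortho to the free hydroxyl, one is wedged between the hydroxyl and a silyloxy group, so bromine should enter at the open one, which is para to the oxygen that becomes O7 and is the future C4a.

Step 7
Reactants: 6 methyl 3-[3-(prenyloxy)-4-(triisopropylsilyloxy)phenyl]oxirane-2-carboxylate; 10 2-bromo-4,5-bis(tert-butyldimethylsilyloxy)phenol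
Product: 11 methyl 3-[2-bromo-4,5-bis(tert-butyldimethylsilyloxy)phenoxy]-2-hydroxy-3-[3-(prenyloxy)-4-(triisopropylsilyloxy)phenyl]propanoate (racemic mixture of both diastereomers)
Conditions: 10 (1.2 equiv), toluene, 90 °C
Reagents that add atoms: none
Why: Opening of a 3-aryl glycidic ester by a phenol at the benzylic carbon: the para silyloxy group of ring B stabilizes positive charge there, so the hydrogen-bonded epoxide should open at that carbon in an SN1-like ion-pair manner, as para-alkoxyphenyl glycidates do with thiophenols and phenols, while the ester disfavours attack at the other carbon; the benzylic stereocenter forms without control and both diastereomers are used.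

Step 8
Reactants: 11 methyl 3-[2-bromo-4,5-bis(tert-butyldimethylsilyloxy)phenoxy]-2-hydroxy-3-[3-(prenyloxy)-4-(triisopropylsilyloxy)phenyl]propanoate
Product: 12 methyl 3-[2-bromo-4,5-bis(tert-butyldimethylsilyloxy)phenoxy]-3-[3-(prenyloxy)-4-(triisopropylsilyloxy)phenyl]-2-(triethylsilyloxy)propanoate (racemic mixture of both diastereomers)
Conditions: TESCl, imidazole, DMAP (cat.), DMF, 20 °C
Reagents that add atoms: chlorotriethylsilane (TESCl), CC[Si](Cl)(CC)CC
Why: Silylation of a secondary alpha-hydroxy ester; the TES ether removes the only acidic O–H before the organolithium step, shields C3–H, and can later be cleaved by weak acid without touching the aryl silyl ethers.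

Step 9
Reactants: 12 methyl 3-[2-bromo-4,5-bis(tert-butyldimethylsilyloxy)phenoxy]-3-[3-(prenyloxy)-4-(triisopropylsilyloxy)phenyl]-2-(triethylsilyloxy)propanoate
Product: 15 6,7-bis(tert-butyldimethylsilyloxy)-3'-(prenyloxy)-3-(triethylsilyloxy)-4'-(triisopropylsilyloxy)flavanone (racemic mixture of cis and trans isomers), via aryllithium 13 (not isolated), via lithium hemiketal 14 (not isolated)
Conditions: n-BuLi (1.05 equiv), THF, −100 → −78 °C; AcOH, −78 °C
Reagents that add atoms: none
Why: This is a Parham cyclization: n-BuLi exchanges the bromine, which stands ortho to the ether oxygen, and gives aryllithium 13. The carbanion at C4a attacks the ester carbonyl C4 within the molecule, giving tetrahedral adduct 14, which loses methoxide (as methanol after the cold acid quench) and leaves ketone 15. Ring C closes in the 6-exo-trig mode, the carbonyl oxygen lying outside the new six-membered ring. The closest known reaction type is the anionic cyclization of ortho-bromoaryl ethers bearing an ester or carboxylate onto that group to give chroman-4-ones. No stereocenter is created; C2 and C3 are carried as a mixture and erased in step 11. The step needs exchange to be faster than butyl addition to the ester and faster than removal of the C3 proton, which would expel the aryloxide; the very low temperature, one equivalent of base, the closeness of the ester to the new carbanion and the bulky TES group next to C3–H are expected to secure this. The ring A site is fixed by the bromine alone, and since the aryl silyl ethers are meta and para to lithium, no silyl shift to carbon is possible. Quenching with acetic acid at −78 °C keeps methoxide from opening the product by beta-elimination.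

Step 10
Reactants: 15 6,7-bis(tert-butyldimethylsilyloxy)-3'-(prenyloxy)-3-(triethylsilyloxy)-4'-(triisopropylsilyloxy)flavanone
Product: 16 6,7-bis(tert-butyldimethylsilyloxy)-3-hydroxy-3'-(prenyloxy)-4'-(triisopropylsilyloxy)flavanone (racemic mixture of cis and trans isomers)
Conditions: PPTS (cat.), MeOH/CH2Cl2, 0 → 20 °C
Reagents that add atoms: none
Why: Acid-catalysed methanolysis of an alkyl TES ether; under pyridinium tosylate the secondary TES ether should cleave, while aryl TBS and TIPS ethers, which are labile to base and fluoride but not to weak acid, and the prenyl ether should remain.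

Step 11
Reactants: 16 6,7-bis(tert-butyldimethylsilyloxy)-3-hydroxy-3'-(prenyloxy)-4'-(triisopropylsilyloxy)flavanone
Product: 18 6,7-bis(tert-butyldimethylsilyloxy)-3-hydroxy-3'-(prenyloxy)-4'-(triisopropylsilyloxy)flavone (achiral), via chromane-3,4-dione 17 (not isolated)
Conditions: (COCl)2, DMSO, CH2Cl2, −78 °C; Et3N, −78 → 0 °C
Reagents that add atoms: none
Why: Swern oxidation of the secondary alpha-hydroxy ketone gives the 3,4-dione 17, whose C2–H is benzylic, alpha to oxygen and alpha to a carbonyl, so triethylamine should enolize it to the conjugated 3-hydroxy-4-pyranone; activated DMSO does not attack the prenyl alkene, and both stereocenters vanish.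

Step 12
Reactants: 18 6,7-bis(tert-butyldimethylsilyloxy)-3-hydroxy-3'-(prenyloxy)-4'-(triisopropylsilyloxy)flavone
Product: 19 3,6,7-trihydroxy-2-[4-hydroxy-3-(prenyloxy)phenyl]-4H-chromen-4-one (CNP0086069.0; achiral)
Conditions: Bu4NF (3.3 equiv), AcOH (4 equiv), THF, 0 °C
Reagents that add atoms: none
Why: Fluoride cleavage of three aryl silyl ethers, driven by Si–F bond formation; acetic acid protonates the phenoxides as they form, which guards the catechol and the enol against air oxidation in base, and neither fluoride nor acetic acid affects the prenyl ether.

## Compound list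

1 | 3,4-dihydroxybenzaldehyde | O=Cc1ccc(O)c(O)c1 | starting material
2 | prenyl bromide (1-bromo-3-methylbut-2-ene) | CC(C)=CCBr | starting material
3 | 4-hydroxy-3-(prenyloxy)benzaldehyde | CC(C)=CCOc1cc(C=O)ccc1O | intermediate
4 | 3-(prenyloxy)-4-(triisopropylsilyloxy)benzaldehyde | CC(C)=CCOc1cc(C=O)ccc1O[Si](C(C)C)(C(C)C)C(C)C | intermediate
5 | methyl chloroacetate | COC(=O)CCl | starting material
6 | methyl 3-[3-(prenyloxy)-4-(triisopropylsilyloxy)phenyl]oxirane-2-carboxylate (racemic, trans expected as main isomer, stereocenters not controlled) | COC(=O)C1OC1c1ccc(O[Si](C(C)C)(C(C)C)C(C)C)c(OCC=C(C)C)c1 | intermediate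
7 | 3,4-bis(tert-butyldimethylsilyloxy)benzaldehyde | CC(C)(C)[Si](C)(C)Oc1ccc(C=O)cc1O[Si](C)(C)C(C)(C)C | intermediate
8 | 3,4-bis(tert-butyldimethylsilyloxy)phenyl formate | O=COc1ccc(O[Si](C)(C)C(C)(C)C)c(O[Si](C)(C)C(C)(C)C)c1 | intermediate (not isolated)
9 | 3,4-bis(tert-butyldimethylsilyloxy)phenol | Oc1ccc(O[Si](C)(C)C(C)(C)C)c(O[Si](C)(C)C(C)(C)C)c1 | intermediate
10 | 2-bromo-4,5-bis(tert-butyldimethylsilyloxy)phenol | Oc1cc(O[Si](C)(C)C(C)(C)C)c(O[Si](C)(C)C(C)(C)C)cc1Br | intermediate
11 | methyl 3-[2-bromo-4,5-bis(tert-butyldimethylsilyloxy)phenoxy]-2-hydroxy-3-[3-(prenyloxy)-4-(triisopropylsilyloxy)phenyl]propanoate (racemic, both diastereomers) | COC(=O)C(O)C(Oc1cc(O[Si](C)(C)C(C)(C)C)c(O[Si](C)(C)C(C)(C)C)cc1Br)c1ccc(O[Si](C(C)C)(C(C)C)C(C)C)c(OCC=C(C)C)c1 | intermediate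
12 | methyl 3-[2-bromo-4,5-bis(tert-butyldimethylsilyloxy)phenoxy]-3-[3-(prenyloxy)-4-(triisopropylsilyloxy)phenyl]-2-(triethylsilyloxy)propanoate (racemic, both diastereomers) | CC[Si](CC)(CC)OC(C(=O)OC)C(Oc1cc(O[Si](C)(C)C(C)(C)C)c(O[Si](C)(C)C(C)(C)C)cc1Br)c1ccc(O[Si](C(C)C)(C(C)C)C(C)C)c(OCC=C(C)C)c1 | intermediate
13 | aryllithium from 12 (lithium in place of bromine at the future C4a) | CC[Si](CC)(CC)OC(C(=O)OC)C(Oc1cc(O[Si](C)(C)C(C)(C)C)c(O[Si](C)(C)C(C)(C)C)cc1[Li])c1ccc(O[Si](C(C)C)(C(C)C)C(C)C)c(OCC=C(C)C)c1 | intermediate (not isolated)
14 | lithium 4-methoxy-chroman-4-olate (tetrahedral adduct of the ring closure, silyl ethers as in 15) | CC[Si](CC)(CC)OC1C(O[Li])(OC)c2cc(O[Si](C)(C)C(C)(C)C)c(O[Si](C)(C)C(C)(C)C)cc2OC1c1ccc(O[Si](C(C)C)(C(C)C)C(C)C)c(OCC=C(C)C)c1 | intermediate (not isolated)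
15 | 6,7-bis(tert-butyldimethylsilyloxy)-3'-(prenyloxy)-3-(triethylsilyloxy)-4'-(triisopropylsilyloxy)flavanone (racemic, cis and trans) | CC[Si](CC)(CC)OC1C(=O)c2cc(O[Si](C)(C)C(C)(C)C)c(O[Si](C)(C)C(C)(C)C)cc2OC1c1ccc(O[Si](C(C)C)(C(C)C)C(C)C)c(OCC=C(C)C)c1 | intermediate
16 | 6,7-bis(tert-butyldimethylsilyloxy)-3-hydroxy-3'-(prenyloxy)-4'-(triisopropylsilyloxy)flavanone (racemic, cis and trans) | OC1C(=O)c2cc(O[Si](C)(C)C(C)(C)C)c(O[Si](C)(C)C(C)(C)C)cc2OC1c1ccc(O[Si](C(C)C)(C(C)C)C(C)C)c(OCC=C(C)C)c1 | intermediate
17 | 6,7-bis(tert-butyldimethylsilyloxy)-2-[3-(prenyloxy)-4-(triisopropylsilyloxy)phenyl]chromane-3,4-dione (racemic at C2) | O=C1C(=O)c2cc(O[Si](C)(C)C(C)(C)C)c(O[Si](C)(C)C(C)(C)C)cc2OC1c1ccc(O[Si](C(C)C)(C(C)C)C(C)C)c(OCC=C(C)C)c1 | intermediate (not isolated)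
18 | 6,7-bis(tert-butyldimethylsilyloxy)-3-hydroxy-3'-(prenyloxy)-4'-(triisopropylsilyloxy)flavone (achiral) | CC(C)=CCOc1cc(-c2oc3cc(O[Si](C)(C)C(C)(C)C)c(O[Si](C)(C)C(C)(C)C)cc3c(=O)c2O)ccc1O[Si](C(C)C)(C(C)C)C(C)C | intermediate
19 | 3,6,7-trihydroxy-2-[4-hydroxy-3-(prenyloxy)phenyl]-4H-chromen-4-one, CNP0086069.0 (achiral) | CC(C)=CCOc1cc(-c2oc3cc(O)c(O)cc3c(=O)c2O)ccc1O | target

## Step count and risks

Total: 12 steps. Longest linear sequence: 9 steps (steps 1–3 or steps 4–6, then steps 7–12).

Step 9 (key step). What may go wrong is direct addition of butyllithium to the aliphatic methyl ester, or removal of the C3 proton followed by loss of the aryloxide. Exchange on a very electron-rich arene is somewhat slower than on a plain aryl bromide, and a methyl ester is a good electrophile. After closure, early collapse of the tetrahedral adduct could also expose the ketone to base-induced ring opening or to a second addition. The fallback sets out from 12 and returns at 15. The ester is converted with Me(MeO)NH·HCl and i-PrMgCl in THF at −20 °C into N-methoxy-N-methyl-3-[2-bromo-4,5-bis(tert-butyldimethylsilyloxy)phenoxy]-3-[3-(prenyloxy)-4-(triisopropylsilyloxy)phenyl]-2-(triethylsilyloxy)propanamide F1. Bromine–lithium exchange with n-BuLi at −100 °C then closes ring C through a chelated tetrahedral adduct that holds until the quench, so no ketone meets base and the less acidic amide alpha proton is harder to remove.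

Step 7. What may go wrong is slow opening by the weakly nucleophilic phenol, which would leave time for 1,2-shift rearrangement of the epoxide to a carbonyl compound or for alkylation of the phenol at carbon. The reason is that a silyloxy group stabilizes the benzylic cation less than a methoxy group does. The fallback sets out from 6 and returns at 12, bypassing 11. MgBr2·OEt2 in ether at 0 °C opens the epoxide at the benzylic carbon to methyl 3-bromo-2-hydroxy-3-[3-(prenyloxy)-4-(triisopropylsilyloxy)phenyl]propanoate F2. TESOTf with 2,6-lutidine at −78 °C gives methyl 3-bromo-3-[3-(prenyloxy)-4-(triisopropylsilyloxy)phenyl]-2-(triethylsilyloxy)propanoate F3. Phenol 10 then replaces the activated benzylic bromide with Ag2CO3 in CH2Cl2 in the dark.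

Step 3. What may go wrong is attack of the base or of an alkoxide on silicon of the aryl silyl ether para to the formyl group, addition of the amide base to the aldehyde, or reversal of the aldol step with this electron-rich aldehyde. The fallback sets out from 4 and returns at 12, bypassing 6 and 11. The lithium enolate of methyl (triethylsilyloxy)acetate (LiN(i-Pr)2, THF, −78 °C, cold quench) adds to 4 and gives methyl 3-hydroxy-3-[3-(prenyloxy)-4-(triisopropylsilyloxy)phenyl]-2-(triethylsilyloxy)propanoate F4. A Mitsunobu etherification of its benzylic hydroxyl with phenol 10 (PPh3, diisopropyl azodicarboxylate, toluene, 0 °C) then makes the O1–C2 bond.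

Step 1. What may go wrong is alkylation at the wrong oxygen or at both oxygens, because the selectivity rests only on the difference in nucleophilicity of the two phenoxides. The fallback sets out from 1 and returns at 3. The more acidic 4-hydroxyl is alkylated first with 2-(trimethylsilyl)ethoxymethyl chloride and K2CO3 (1 equiv) in acetone to give 3-hydroxy-4-{[2-(trimethylsilyl)ethoxy]methoxy}benzaldehyde F5. Prenylation with 2 and K2CO3 in DMF gives 3-(prenyloxy)-4-{[2-(trimethylsilyl)ethoxy]methoxy}benzaldehyde F6. Bu4NF in THF at 60 °C then removes the temporary group without acid.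

## Further compounds

F1 | step 9 | N-methoxy-N-methyl-3-[2-bromo-4,5-bis(tert-butyldimethylsilyloxy)phenoxy]-3-[3-(prenyloxy)-4-(triisopropylsilyloxy)phenyl]-2-(triethylsilyloxy)propanamide (racemic, both diastereomers) | CC[Si](CC)(CC)OC(C(=O)N(C)OC)C(Oc1cc(O[Si](C)(C)C(C)(C)C)c(O[Si](C)(C)C(C)(C)C)cc1Br)c1ccc(O[Si](C(C)C)(C(C)C)C(C)C)c(OCC=C(C)C)c1
F2 | step 7 | methyl 3-bromo-2-hydroxy-3-[3-(prenyloxy)-4-(triisopropylsilyloxy)phenyl]propanoate (racemic, both diastereomers) | COC(=O)C(O)C(Br)c1ccc(O[Si](C(C)C)(C(C)C)C(C)C)c(OCC=C(C)C)c1
F3 | step 7 | methyl 3-bromo-3-[3-(prenyloxy)-4-(triisopropylsilyloxy)phenyl]-2-(triethylsilyloxy)propanoate (racemic, both diastereomers) | CC[Si](CC)(CC)OC(C(=O)OC)C(Br)c1ccc(O[Si](C(C)C)(C(C)C)C(C)C)c(OCC=C(C)C)c1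
F4 | step 3 | methyl 3-hydroxy-3-[3-(prenyloxy)-4-(triisopropylsilyloxy)phenyl]-2-(triethylsilyloxy)propanoate (racemic, both diastereomers) | CC[Si](CC)(CC)OC(C(=O)OC)C(O)c1ccc(O[Si](C(C)C)(C(C)C)C(C)C)c(OCC=C(C)C)c1
F5 | step 1 | 3-hydroxy-4-{[2-(trimethylsilyl)ethoxy]methoxy}benzaldehyde | C[Si](C)(C)CCOCOc1ccc(C=O)cc1O
F6 | step 1 | 3-(prenyloxy)-4-{[2-(trimethylsilyl)ethoxy]methoxy}benzaldehyde | CC(C)=CCOc1cc(C=O)ccc1OCOCC[Si](C)(C)C
A1 | alternative 1 | 6,7,4'-tris(methoxymethoxy)-3'-(prenyloxy)-3-[2-(trimethylsilyl)ethoxy]flavone | CC(C)=CCOc1cc(-c2oc3cc(OCOC)c(OCOC)cc3c(=O)c2OCC[Si](C)(C)C)ccc1OCOC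
A2 | alternative 1 | 2-{[4-(methoxymethoxy)-3-(prenyloxy)benzoyl]oxy}-4,5-bis(methoxymethoxy)benzoyl chloride | CC(C)=CCOc1cc(C(=O)Oc2cc(OCOC)c(OCOC)cc2C(=O)Cl)ccc1OCOC
A3 | alternative 1 | {[2-(trimethylsilyl)ethoxy]methylidene}triphenylphosphorane | C[Si](C)(C)CCOC=P(c1ccccc1)(c1ccccc1)c1ccccc1
A4 | alternative 2 | 6,7,4'-tris(methoxymethoxy)-3'-(prenyloxy)flavone | CC(C)=CCOc1cc(-c2cc(=O)c3cc(OCOC)c(OCOC)cc3o2)ccc1OCOC
A5 | alternative 2 | 2-iodo-4,5-bis(methoxymethoxy)phenol | Oc1cc(OCOC)c(OCOC)cc1I
A6 | alternative 2 | 4-ethynyl-1-(methoxymethoxy)-2-(prenyloxy)benzene | C#Cc1ccc(OCOC)c(OCC=C(C)C)c1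
A7 | alternative 2 | carbon monoxide | [C-]#[O+]
A8 | alternative 3 | 6,7,4'-tris(methoxymethoxy)-3'-(prenyloxy)flavan-3,4-diol (racemic diastereomer mixture) | CC(C)=CCOc1cc(C2Oc3cc(OCOC)c(OCOC)cc3C(O)C2O)ccc1OCOC
A9 | alternative 3 | 2-[2-formyl-4,5-bis(methoxymethoxy)phenoxy]-2-[4-(methoxymethoxy)-3-(prenyloxy)phenyl]acetaldehyde (racemic) | O=CC(Oc1cc(OCOC)c(OCOC)cc1C=O)c1ccc(OCOC)c(OCC=C(C)C)c1
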